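What stands in the flask at 5.0 min, and how much of it is target?

| flask | substrate | partner | remark | time |
|---|---|---|---|---|
| summer | 1.5 M | 0.50 equiv | run made earlier |  |
| midnight | 1.5 M | 0.75 equiv | run made earlier |  |
| winter | 0.75 M | 1 equiv | run made earlier |  |
| flask | 1.5 M | 1.00 equiv |  | 5.0 min |

- summer (time / min: target / %, side product / %): 0.417: 9.3, 87.5; 0.833: 8.1, 91.1; 1.33: 8.2, 91.6; 1.50: 8.0, 90.7; 2.00: 8.8, 91.1; 2.50: 8.0, 91.5; 3.00: 8.0, 91.5
- midnight (time / min: target / %, side product / %): 0.417: 8.1, 87.4; 0.833: 8.2, 91.0; 1.33: 8.2, 90.5; 1.50: 7.5, 91.4; 2.00: 7.5, 91.0; 2.50: 8.7, 91.7; 3.00: 8.0, 91.6
- winter (time / min: target / %, side product / %): 0.250: 8.0, 76.7; 0.417: 8.6, 88.0; 0.833: 8.2, 91.2; 1.50: 8.0, 90.4; 3.00: 7.4, 91.7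

(each reading ± 0.5 percentage points)

- at 5.0 min, what has stopped the reaction, if anything has (it is still moving / all of the substrate has reacted / forward and back rates have come level / the partner has run out first)
- the target standing at 5.0 min, as a percentage of the substrate charged
- the side product standing at 5.0 min, as a percentage of the substrate charged
- amount of target if the flask were left three thousand times as long, in percent of the substrate charged

- the earlier runs were read with a standard deviation of 0.5 percentage points
- steps that have been proposed: substrate -> target; partner <-> dormant form; partner + intermediate A <-> intermediate C; substrate <-> intermediate B; intermediate B -> side product; substrate -> intermediate A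
- the reaction counts as stopped when no species that holds the substrate changes by six tenths of a point or more over the second half of the time

Minutes of the meeting on this flask. The first speaker wrote the balance of the reagent charged in the smaller amount, which in the summer run is the partner at 0.50 equiv. She pointed out that target and side product together reached 99.5% of the substrate there, more than that charge, so the products do not take up partner one for one.

The second speaker added that the side product stood at 91.5%, 91.6% and 91.7% at the last readings, although the partner charge and [substrate] differed between the runs. He proposed carrying one number, the target share, or selectivity: target divided by target plus side product. From the last two readings of each run it came to 8.06%, a reading with its scatter.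

The minute-taker's own reckoning applied that share to the summer total, the summer run having the flask's [substrate], and gave 8.02% of target. She noted that the flask is read at 5.0 min, later than the last summer reading at 3.00 min.

The forecast, tabled next, said all of the substrate has reacted, with target 8% (range 7.7% to 8.4%), side product 91.4% (range 90.9% to 91.9%) and 8.1% of target on long standing. Its ground was that “The ratio is fixed by parallel branches”.

The flask gives: all of the substrate has reacted, with target 8.53%, side product 90.9%, and 8.53% of target on long standing.

    substrate → target (k = 0.0240 s⁻¹)
    partner ⇌ dormant form (K = 1.70, k = 0.110 s⁻¹)
    partner + intermediate A ⇌ intermediate C (K = 0.290 M⁻¹, k = 0.00240 M⁻¹ s⁻¹)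
    substrate ⇌ intermediate B (K = 12.0, k = 0.290 s⁻¹)
    intermediate B → side product (k = 0.180 s⁻¹)
    substrate → intermediate A (k = 0.00160 s⁻¹)

The flask's target stands just above the forecast's range but inside the tolerance, and its substrate is down to 0% with 37% of the partner still free. The carried share, applied to this flask's products, gives 8.01% of target against the 8.53% found. The neighbouring flask has [substrate] at 2.5 M with the same equivalents. There the same reckoning gives 8.01%, and the flask shows 8.53% of target beside 90.9% of side product, with 37.0% of its partner free.

The runs were generated by integration with made-up constants; the scatter is artificial.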